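**Retrosynthetic overview**
- The target is F–CH2–P–CH2–P–CH2–F (F = propionylfilicinic acid ring, P = propionylphloroglucinol ring). Cut the two outer CH2–aryl bonds to give the central bis(propionylphloroglucinyl)methane and two aminomethyl (Mannich) derivatives of propionylfilicinic acid.
- Central unit: open both benzene rings at once at their C(acyl)–C(OH) bonds (double Claisen). This leads back to a methylene-bridged bis(4-hydroxy-2-pyrone), i.e. two 4-hydroxy-6-(2-oxobutyl)-2-pyrones plus formaldehyde. The pyrone has a single nucleophilic carbon, which fixes the bridge position.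
- Pyrone: triacetic acid lactone dianion plus a propionyl Weinreb amide.
- Filicinic unit: flopropione by dearomative geminal C-dimethylation, then a Mannich reaction.
- Ring order: the two central benzene rings are formed together in step 2; the two terminal cyclohexadienone rings are the dearomatised ring of flopropione and are not built.

Assumption: the target SMILES has no stereocentre and no stereogenic double bond (achiral, drawn as one enol tautomer), so "single enantiomer" is taken to mean this one achiral compound and no stereocontrol is needed.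

**Step 1**
Reactants: 1 4-hydroxy-6-methyl-2H-pyran-2-one (triacetic acid lactone); 2 N-methoxy-N-methylpropanamide
Product: 3 4-hydroxy-6-(2-oxobutyl)-2H-pyran-2-one
Conditions: LDA (2.2 equiv), THF, −78 °C, 1 h; 2 (1.05 equiv), −78 → 0 °C; 1 M HCl
Reagents that add atoms: N-methoxy-N-methylpropanamide CCC(=O)N(C)OC
Why: Claisen-type C-acylation of the lactone dianion (O-4 and the vinylogous 6-CH3 deprotonated), which reacts at the 6-CH2 terminus, while the Weinreb amide holds the adduct as a chelated tetrahedral intermediate so the acidic product cannot quench unreacted dianion.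

**Step 2**
Reactants: 3 4-hydroxy-6-(2-oxobutyl)-2H-pyran-2-one (2 equiv); 4 paraformaldehyde (formaldehyde source)
Product: 7 bis(2,4,6-trihydroxy-3-propanoylphenyl)methane, via bis-pyrone 5 (not isolated), via bis(triketo ester) 6 (not isolated)
Conditions: (CH2O)n (0.5 equiv per 3), Et3N (5 mol %), MeOH, 60 °C, 2 h; then Mg(OMe)2 (10 equiv, 7% in MeOH), reflux, 16 h, Ar; cold 2 M HCl
Reagents that add atoms: formaldehyde C=O (as paraformaldehyde 4); methanol CO (its OMe groups are present only in intermediate 6 and leave again)
Why: Proposed new method: the only strongly nucleophilic carbon of 3 (C-3 of the vinylogous acid) is bridged by formaldehyde (Knoevenagel–Michael, dicoumarol-type), which fixes the bridge position before any arene exists; Mg(OMe)2 then opens each lactone by chelation-assisted methanolysis to the 3,5,7-triketo ester chelate, whose doubly activated C-6 methylene closes onto the ester (6-exo-trig Claisen/Dieckmann), while the competing aldol (resorcylate) mode cannot aromatise because C-2 already carries the bridge, and enolisation to the phenoxide makes each closure irreversible, so two benzene rings form in one operation (excess Mg(OMe)2 also takes up the water from the bridging); the closest known reactions are the formaldehyde bridging of 4-hydroxy-2-pyrones and the Mg(OMe)2-mediated biomimetic recyclisation of single 6-(2-oxoalkyl)-4-hydroxy-2-pyrones to acylphloroglucinols.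

**Step 3**
Reactants: 8 1-(2,4,6-trihydroxyphenyl)propan-1-one (flopropione); 9 iodomethane
Product: 10 3,5-dihydroxy-6,6-dimethyl-2-propanoylcyclohexa-2,4-dien-1-one (propionylfilicinic acid)
Conditions: NaOMe (3.0 equiv), MeI (2.5 equiv), MeOH, 0 °C → rt, 16 h; 1 M HCl
Reagents that add atoms: iodomethane CI
Why: Dearomative C-methylation of the phloroglucinol polyanion (Riedl-type filicinic acid synthesis), in which the first methylated ring carbon is the most nucleophilic and takes the second methyl to give the gem-dimethyl dienone; mono-, over- and O-methylated by-products are removed by crystallisation or chromatography.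

**Step 4**
Reactants: 10 propionylfilicinic acid; 11 N,N,N',N'-tetramethylmethanediamine [bis(dimethylamino)methane]
Product: 12 4-[(dimethylamino)methyl]-3,5-dihydroxy-6,6-dimethyl-2-propanoylcyclohexa-2,4-dien-1-one (zwitterionic Mannich base)
Conditions: 11 (1.5 equiv), CH2Cl2, 0 °C → rt, 2 h (10 added slowly to 11); evaporate, triturate with Et2O
Reagents that add atoms: N,N,N',N'-tetramethylmethanediamine CN(C)CN(C)C
Why: Mannich reaction in which the strongly acidic cyclic triketone (pKa about 4–5) protonates the aminal and its only free ring carbon (C-4) captures the released aminomethyl electrophile, with excess aminal suppressing the methylene-bis(filicinic) by-product.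

**Step 5**
Reactants: 7 bis(2,4,6-trihydroxy-3-propanoylphenyl)methane; 12 Mannich base (2.3 equiv)
Product: 15 target tetramer 4,4'-{methylenebis[(2,4,6-trihydroxy-5-propanoyl-3,1-phenylene)methylene]}bis(3,5-dihydroxy-6,6-dimethyl-2-propanoylcyclohexa-2,4-dien-1-one), via methylidene trione 13 (not isolated), via mono-adduct 14 (not isolated)
Conditions: 1,4-dioxane, 80 °C, N2 sweep, 6 h; 1 M HCl wash
Reagents that add atoms: none
Why: Thermal retro-Mannich (E1cB) loss of dimethylamine gives the 2-methylidene-1,3-dione 13, a strong Michael acceptor that is trapped by the one free, doubly OH-flanked carbon of each ring of 7 (Friedel–Crafts-type Michael addition, then re-aromatisation), once per ring, with the N2 sweep removing the amine that could otherwise scramble the methylene bridges.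

**Compound list**
1 | 4-hydroxy-6-methyl-2H-pyran-2-one (triacetic acid lactone) | CC1=CC(O)=CC(=O)O1 | starting material
2 | N-methoxy-N-methylpropanamide | CCC(=O)N(C)OC | starting material
3 | 4-hydroxy-6-(2-oxobutyl)-2H-pyran-2-one | CCC(=O)CC1=CC(O)=CC(=O)O1 | intermediate
4 | paraformaldehyde (as formaldehyde) | C=O | starting material
5 | 3,3'-methylenebis[4-hydroxy-6-(2-oxobutyl)-2H-pyran-2-one] (bis-pyrone, not isolated) | CCC(=O)CC1=CC(O)=C(CC2=C(O)C=C(CC(=O)CC)OC2=O)C(=O)O1 | intermediate
6 | dimethyl 2,4-bis(3,5-dioxoheptanoyl)pentanedioate (bis(triketo ester), Mg chelate in the flask, not isolated; no defined configuration, both CH centres are lost on cyclisation) | COC(=O)C(CC(C(=O)OC)C(=O)CC(=O)CC(=O)CC)C(=O)CC(=O)CC(=O)CC | intermediate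
7 | bis(2,4,6-trihydroxy-3-propanoylphenyl)methane | CCC(=O)c1c(O)cc(O)c(Cc2c(O)cc(O)c(C(=O)CC)c2O)c1O | intermediate
8 | 1-(2,4,6-trihydroxyphenyl)propan-1-one (flopropione) | CCC(=O)c1c(O)cc(O)cc1O | starting material
9 | iodomethane | CI | starting material
10 | 3,5-dihydroxy-6,6-dimethyl-2-propanoylcyclohexa-2,4-dien-1-one (propionylfilicinic acid) | CCC(=O)C1=C(O)C=C(O)C(C)(C)C1=O | intermediate
11 | N,N,N',N'-tetramethylmethanediamine | CN(C)CN(C)C | starting material
12 | 4-[(dimethylamino)methyl]-3,5-dihydroxy-6,6-dimethyl-2-propanoylcyclohexa-2,4-dien-1-one | CCC(=O)C1=C(O)C(CN(C)C)=C(O)C(C)(C)C1=O | intermediate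
13 | 3-hydroxy-4,4-dimethyl-6-methylidene-2-propanoylcyclohex-2-ene-1,5-dione (not isolated) | CCC(=O)C1=C(O)C(C)(C)C(=O)C(=C)C1=O | intermediate
14 | 4-{[2,4,6-trihydroxy-5-propanoyl-3-(2,4,6-trihydroxy-3-propanoylbenzyl)phenyl]methyl}-3,5-dihydroxy-6,6-dimethyl-2-propanoylcyclohexa-2,4-dien-1-one (mono-adduct, not isolated) | CCC(=O)C1=C(O)C(Cc2c(O)c(Cc3c(O)cc(O)c(C(=O)CC)c3O)c(O)c(C(=O)CC)c2O)=C(O)C(C)(C)C1=O | intermediate
15 | 4,4'-{methylenebis[(2,4,6-trihydroxy-5-propanoyl-3,1-phenylene)methylene]}bis(3,5-dihydroxy-6,6-dimethyl-2-propanoylcyclohexa-2,4-dien-1-one) (CNP0541376.0, achiral) | CCC(=O)C1=C(O)C(Cc2c(O)c(Cc3c(O)c(CC4=C(O)C(C)(C)C(=O)C(C(=O)CC)=C4O)c(O)c(C(=O)CC)c3O)c(O)c(C(=O)CC)c2O)=C(O)C(C)(C)C1=O | target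

**Step count and risks**
Total step count: 5. Longest linear sequence: 3 steps (1 → 3 → 7 → 15, steps 1, 2 and 5; the branch 8 → 10 → 12 → 15 is also 3).

The three steps most likely to fail:

Step 2 (one-pot bridging and double recyclisation). The main dangers are a Hagemann-type intramolecular aldol between the two opened chains across the CH2 bridge (they are 1,5-dicarbonyl related) and base-mediated methylene exchange in 7. The fallback sets out from 3 and closes each benzene ring before the bridge exists. Pyrone 3 alone is treated with Mg(OMe)2 in refluxing MeOH, which opens the lactone to methyl 3,5,7-trioxononanoate F2 (not isolated) and cyclises it (Claisen) to flopropione 8. A four-fold excess of 8 (the excess is recovered) is then bridged with paraformaldehyde 4 in 1% aq KOH at 0 °C for a few minutes. This passes through 1-[2,4,6-trihydroxy-3-(hydroxymethyl)phenyl]propan-1-one F3, which alkylates a second molecule of 8, and the route is rejoined at 7.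

Step 5 (double cross-coupling). The dangers are self-reaction of the very electrophilic methylidene trione 13 and amine-mediated scrambling of the bridges. The fallback reverses the polarity and sets out from 7. Both free ring carbons of 7 are aminomethylated with excess 11 (MeCN, rt) to give the bis-Mannich base 1,1'-{methylenebis[5-((dimethylamino)methyl)-2,4,6-trihydroxy-3,1-phenylene]}bis(propan-1-one) F4. This is heated with 10 (2.2 equiv) in dioxane, so that the electrophile is the milder phenol-derived quinone methide and the nucleophile is the acidic triketone 10, which has only one nucleophilic carbon. The reaction passes through the mono-exchanged Mannich base 4-{[3-({3-[(dimethylamino)methyl]-2,4,6-trihydroxy-5-propanoylphenyl}methyl)-2,4,6-trihydroxy-5-propanoylphenyl]methyl}-3,5-dihydroxy-6,6-dimethyl-2-propanoylcyclohexa-2,4-dien-1-one F5 and comes back at 15; step 4 and compound 12 are then not needed.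

Step 1 (dianion acylation). The dangers are poor solubility of the dianion and proton transfer instead of acylation. The fallback sets out from 1 and replaces acylation by aldol addition then oxidation. The same LDA dianion is trapped with propanal at −78 °C to give racemic 4-hydroxy-6-(2-hydroxybutyl)-2H-pyran-2-one F1. Its secondary alcohol is oxidised with Jones reagent in acetone at 0 °C, which removes the stereocentre, and the route is rejoined at 3.

**Further compounds**
F1 | step 1 | 4-hydroxy-6-(2-hydroxybutyl)-2H-pyran-2-one (racemic) | CCC(O)CC1=CC(O)=CC(=O)O1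
F2 | step 2 | methyl 3,5,7-trioxononanoate | COC(=O)CC(=O)CC(=O)CC(=O)CC
F3 | step 2 | 1-[2,4,6-trihydroxy-3-(hydroxymethyl)phenyl]propan-1-one | CCC(=O)c1c(O)cc(O)c(CO)c1O
F4 | step 5 | 1,1'-{methylenebis[5-((dimethylamino)methyl)-2,4,6-trihydroxy-3,1-phenylene]}bis(propan-1-one) | CCC(=O)c1c(O)c(CN(C)C)c(O)c(Cc2c(O)c(CN(C)C)c(O)c(C(=O)CC)c2O)c1O
F5 | step 5 | 4-{[3-({3-[(dimethylamino)methyl]-2,4,6-trihydroxy-5-propanoylphenyl}methyl)-2,4,6-trihydroxy-5-propanoylphenyl]methyl}-3,5-dihydroxy-6,6-dimethyl-2-propanoylcyclohexa-2,4-dien-1-one | CCC(=O)C1=C(O)C(Cc2c(O)c(Cc3c(O)c(CN(C)C)c(O)c(C(=O)CC)c3O)c(O)c(C(=O)CC)c2O)=C(O)C(C)(C)C1=O
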